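**Retrosynthetic overview**

1. Ester C–O: acylation of the secondary allylic OH of diol 18; the C5 carbinol comes from hydroxyl-directed anti reduction of β-hydroxy enone 16.
2. Seven-membered ring (closed last): ring-closing metathesis forms C6=C7 in 15. The C3a–C4 bond and the tertiary C3a–OH come from aldol addition of a methyl isopropenyl ketone enolate to cyclopentanone 11, anti to its cis methyl/isopropyl face.
3. Quaternary C8a: allyl Grignard 1,2-addition to enal 5 and anionic oxy-Cope shift, then oxidative removal of the formyl handle to give 11.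
4. Five-membered ring: one-flask oxidative ring contraction of the cyclohexene ring of (S)-p-menth-1-ene 2 (from (S)-limonene 1). The enabling feature is the single ring alkene C1=C2 (C1 carries the methyl group): cleavage gives a 6-oxoheptanal in which the aldehyde α-carbon (old C3) and the ketone carbon (old C1) can close only a five-membered ring, so old C2 is pushed out as a formyl group next to the isopropyl-bearing stereocentre (old C4).
5. Ring order: six-membered carbocycle (chiral pool) → five-membered ring (step 2) → seven-membered ring (step 7).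

Key step: step 2

Assumption: the SMILES is read as the (3R,3aS,5R,8aR) isomer (ring-fusion OH, ring-fusion methyl and isopropyl all cis; ester oxygen trans to the ring-fusion OH), and (S)-(−)-limonene of high enantiomeric purity is taken as the commercial source of chirality.

**Route**

Step 1
Reactants: 1 (S)-(−)-limonene
Product: 2 (S)-p-menth-1-ene [(4S)-1-methyl-4-(propan-2-yl)cyclohex-1-ene]
Conditions: H2 (1 atm), RhCl(PPh3)3 (2 mol%), benzene–EtOH, rt
Reagents that add atoms: none
Why: Chemoselective homogeneous hydrogenation with Wilkinson's catalyst should reduce the unhindered 1,1-disubstituted isopropenyl alkene much faster than the trisubstituted ring alkene, and the C4 stereocentre is not involved.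

Step 2
Reactants: 2 (S)-p-menth-1-ene
Product: 5 (5R)-2-methyl-5-(propan-2-yl)cyclopent-1-ene-1-carbaldehyde, via ozonide 3 (not isolated), via keto-aldehyde 4 (not isolated)
Conditions: O3, CH2Cl2, −78 °C; Me2S, −78 °C → rt; solvent exchange to toluene without isolation, piperidine (0.3 equiv), AcOH (0.3 equiv), 80 °C
Reagents that add atoms: ozone ([O-][O+]=O)
Why: Ozone adds to the only C=C and the secondary ozonide 3 is reduced by Me2S to the 1,6-keto-aldehyde 4; piperidinium acetate then forms the enamine of the aldehyde, whose α-carbon adds to the methyl ketone and water is lost to give the tetrasubstituted enal. The closest known reaction type is the ozonolysis/intramolecular aldol condensation ring contraction of 1-methylcyclohexenes of the limonene series. The ring closes in a 5-(enolexo)-exo-trig aldol, so five of the six ring carbons of 2 become the cyclopentene and the sixth leaves the ring as the formyl carbon. No new stereocentre is formed; the isopropyl-bearing carbon is β to the aldehyde in 4 and allylic in 5, so it should keep its configuration. The step needs aldol regioselectivity (aldehyde α-carbon onto the ketone, not ketone enolate onto the aldehyde, which would give an acetylcyclopentene); amine/acid catalysis, which activates the aldehyde as its enamine, should secure this. The formyl group placed beside the stereocentre then serves as the handle for the stereocontrolled allyl transfer of steps 3 and 4.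

Step 3
Reactants: 5 (5R)-2-methyl-5-(propan-2-yl)cyclopent-1-ene-1-carbaldehyde
Product: 6 1-[(5R)-2-methyl-5-(propan-2-yl)cyclopent-1-en-1-yl]but-3-en-1-ol (both carbinol epimers)
Conditions: allylMgBr, Et2O, −78 → 0 °C; H2O
Reagents that add atoms: allylmagnesium bromide (C=CC[Mg]Br)
Why: Grignard 1,2-addition to the enal (the fully substituted β-carbon excludes conjugate addition) should give the 1,5-dien-3-ol; the new carbinol centre is destroyed in step 4, so its configuration does not matter.

Step 4
Reactants: 6 1-[(5R)-2-methyl-5-(propan-2-yl)cyclopent-1-en-1-yl]but-3-en-1-ol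
Product: 9 (2R,5R)-2-methyl-5-(propan-2-yl)-2-(prop-2-en-1-yl)cyclopentane-1-carbaldehyde (C1 epimers), via potassium alkoxide 7 (not isolated), via potassium enolate 8 (not isolated)
Conditions: KH, 18-crown-6, THF, 0 °C → rt; H2O, −78 °C
Reagents that add atoms: none
Why: Anionic oxy-Cope rearrangement ([3,3]) of the potassium dienolate should move the allyl group from the carbinol carbon to the methyl-bearing ring carbon through a chair transition state on the face away from the neighbouring isopropyl group, which sets the quaternary centre with methyl cis to isopropyl; protonation of enolate 8 gives the aldehyde.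

Step 5
Reactants: 9 (2R,5R)-2-methyl-5-(propan-2-yl)-2-(prop-2-en-1-yl)cyclopentane-1-carbaldehyde
Product: 11 (2R,5R)-2-methyl-5-(propan-2-yl)-2-(prop-2-en-1-yl)cyclopentan-1-one, via hydroperoxy aldehyde 10 (not isolated)
Conditions: O2 (1 atm), Cu(OAc)2 (10 mol%), 2,2'-bipyridine (10 mol%), DABCO, DMF, 40 °C
Reagents that add atoms: dioxygen (O=O)
Why: Copper-catalysed aerobic oxidative deformylation of an α-branched aldehyde (oxygenation of the enol to the α-hydroperoxy aldehyde, then C–C cleavage with loss of formic acid) should give the ketone without touching the quaternary centre, and the weak amine base should leave the now α-positioned isopropyl centre unchanged.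

Step 6
Reactants: 11 (2R,5R)-2-methyl-5-(propan-2-yl)-2-(prop-2-en-1-yl)cyclopentan-1-one; 12 3-methylbut-3-en-2-one
Product: 15 1-[(1S,2R,5R)-1-hydroxy-2-methyl-5-(propan-2-yl)-2-(prop-2-en-1-yl)cyclopentyl]-3-methylbut-3-en-2-one, via lithium enolate 13 (not isolated), via cerium enolate 14 (not isolated)
Conditions: 12, LDA, THF, −78 °C; anhydrous CeCl3, −78 °C; then 11, −78 °C; H2O
Reagents that add atoms: none
Why: Aldol addition of the kinetic, weakly basic organocerium enolate (which suppresses enolization and retro-aldol) should occur on the carbonyl face opposite to the cis methyl and isopropyl groups, so the new CH2 chain ends cis to the allyl group and the tertiary OH cis to methyl and isopropyl.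

Step 7
Reactants: 15 1-[(1S,2R,5R)-1-hydroxy-2-methyl-5-(propan-2-yl)-2-(prop-2-en-1-yl)cyclopentyl]-3-methylbut-3-en-2-one
Product: 16 (3R,3aS,8aR)-3a-hydroxy-6,8a-dimethyl-3-(propan-2-yl)-2,3,3a,4,8,8a-hexahydroazulen-5(1H)-one
Conditions: Grubbs second-generation catalyst (5 mol%), CH2Cl2 (0.005 M), 40 °C
Reagents that add atoms: none
Why: Ring-closing metathesis of the allyl group with the 1,1-disubstituted enone alkene should close the seven-membered ring as a trisubstituted cycloheptenone with loss of ethene; the ring is cis-fused because both chains sit on the same face.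

Step 8
Reactants: 16 (3R,3aS,8aR)-3a-hydroxy-6,8a-dimethyl-3-(propan-2-yl)-2,3,3a,4,8,8a-hexahydroazulen-5(1H)-one
Product: 18 (3R,3aS,5R,8aR)-6,8a-dimethyl-3-(propan-2-yl)-1,2,3,3a,4,5,8,8a-octahydroazulene-3a,5-diol, via alkoxyborohydride 17 (not isolated)
Conditions: Me4NBH(OAc)3, MeCN–AcOH, −30 → 0 °C; aqueous work-up
Reagents that add atoms: none
Why: Evans–Saksena reduction: the tertiary hydroxyl exchanges an acetate on boron and delivers hydride internally to the same face of the enone carbonyl (1,2-reduction), which should give the anti (trans) 1,3-diol, C5 R.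

Step 9
Reactants: 18 (3R,3aS,5R,8aR)-6,8a-dimethyl-3-(propan-2-yl)-1,2,3,3a,4,5,8,8a-octahydroazulene-3a,5-diol; 19 3,4-dimethoxybenzoyl chloride
Product: 20 (3R,3aS,5R,8aR)-3a-hydroxy-6,8a-dimethyl-3-(propan-2-yl)-1,2,3,3a,4,5,8,8a-octahydroazulen-5-yl 3,4-dimethoxybenzoate
Conditions: Et3N, DMAP (cat.), CH2Cl2, 0 °C → rt
Reagents that add atoms: none
Why: DMAP-catalysed acyl transfer should esterify the secondary allylic alcohol only, because the tertiary ring-fusion alcohol is too hindered to be acylated under these conditions.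

**Compound list**

1 | (S)-(−)-limonene [(4S)-1-methyl-4-(prop-1-en-2-yl)cyclohex-1-ene] | CC1=CC[C@H](CC1)C(C)=C | starting material
2 | (S)-p-menth-1-ene [(4S)-1-methyl-4-(propan-2-yl)cyclohex-1-ene] | CC1=CC[C@H](CC1)C(C)C | intermediate
3 | secondary ozonide of 2 [1-methyl-4-(propan-2-yl)-7,8,9-trioxabicyclo[4.2.1]nonane; isopropyl centre as in 2, bridgeheads unassigned] | CC12CC[C@H](C(C)C)CC(O1)OO2 | intermediate
4 | (3S)-6-oxo-3-(propan-2-yl)heptanal | O=CC[C@H](CCC(C)=O)C(C)C | intermediate
5 | (5R)-2-methyl-5-(propan-2-yl)cyclopent-1-ene-1-carbaldehyde | O=CC1=C(C)CC[C@@H]1C(C)C | intermediate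
6 | 1-[(5R)-2-methyl-5-(propan-2-yl)cyclopent-1-en-1-yl]but-3-en-1-ol (both carbinol epimers) | C=CCC(O)C1=C(C)CC[C@@H]1C(C)C | intermediate
7 | potassium 1-[(5R)-2-methyl-5-(propan-2-yl)cyclopent-1-en-1-yl]but-3-en-1-olate | [K+].[O-]C(CC=C)C1=C(C)CC[C@@H]1C(C)C | intermediate
8 | potassium [(2R,5R)-2-methyl-5-(propan-2-yl)-2-(prop-2-en-1-yl)cyclopentylidene]methanolate | [K+].[O-]C=C1[C@@H](C(C)C)CC[C@]1(C)CC=C | intermediate
9 | (2R,5R)-2-methyl-5-(propan-2-yl)-2-(prop-2-en-1-yl)cyclopentane-1-carbaldehyde (C1 epimers) | O=CC1[C@@H](C(C)C)CC[C@]1(C)CC=C | intermediate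
10 | (2R,5R)-1-hydroperoxy-2-methyl-5-(propan-2-yl)-2-(prop-2-en-1-yl)cyclopentane-1-carbaldehyde | O=CC1(OO)[C@@H](C(C)C)CC[C@]1(C)CC=C | intermediate
11 | (2R,5R)-2-methyl-5-(propan-2-yl)-2-(prop-2-en-1-yl)cyclopentan-1-one | O=C1[C@@H](C(C)C)CC[C@]1(C)CC=C | intermediate
12 | 3-methylbut-3-en-2-one | CC(=O)C(C)=C | starting material
13 | lithium 3-methylbuta-1,3-dien-2-olate | [Li+].[O-]C(=C)C(C)=C | intermediate
14 | dichlorocerium(III) 3-methylbuta-1,3-dien-2-olate | C=C(C)C(=C)O[Ce](Cl)Cl | intermediate
15 | 1-[(1S,2R,5R)-1-hydroxy-2-methyl-5-(propan-2-yl)-2-(prop-2-en-1-yl)cyclopentyl]-3-methylbut-3-en-2-one | C=C(C)C(=O)C[C@]1(O)[C@@H](C(C)C)CC[C@]1(C)CC=C | intermediate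
16 | (3R,3aS,8aR)-3a-hydroxy-6,8a-dimethyl-3-(propan-2-yl)-2,3,3a,4,8,8a-hexahydroazulen-5(1H)-one | O=C1C[C@]2(O)[C@@H](C(C)C)CC[C@]2(C)CC=C1C | intermediate
17 | tetramethylammonium diacetoxy(hydrido)borate ester of the tertiary hydroxyl of 16 | O=C1C[C@]2(O[BH-](OC(C)=O)OC(C)=O)[C@@H](C(C)C)CC[C@]2(C)CC=C1C.C[N+](C)(C)C | intermediate
18 | (3R,3aS,5R,8aR)-6,8a-dimethyl-3-(propan-2-yl)-1,2,3,3a,4,5,8,8a-octahydroazulene-3a,5-diol | O[C@@H]1C[C@]2(O)[C@@H](C(C)C)CC[C@]2(C)CC=C1C | intermediate
19 | 3,4-dimethoxybenzoyl chloride | COc1ccc(C(Cl)=O)cc1OC | starting material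
20 | (3R,3aS,5R,8aR)-3a-hydroxy-6,8a-dimethyl-3-(propan-2-yl)-1,2,3,3a,4,5,8,8a-octahydroazulen-5-yl 3,4-dimethoxybenzoate | COc1ccc(C(=O)O[C@@H]2C[C@]3(O)[C@@H](C(C)C)CC[C@]3(C)CC=C2C)cc1OC | target

**Step count**

Total step count: 9. Longest linear sequence: 9 steps (1 → 20; 12 and 19 are commercial).

**Steps most likely to fail**

Step 4. The potassium alkoxide may fragment by retro-allylation instead of rearranging, or the [3,3] shift may discriminate the two ring faces poorly when it has to form the quaternary centre. The fallback builds that centre by an orthoester Claisen rearrangement; it sets out from 5 and comes back to the route at 11. Luche reduction of 5 (NaBH4, CeCl3, MeOH) should give [(5R)-2-methyl-5-(propan-2-yl)cyclopent-1-en-1-yl]methanol F1. Johnson–Claisen rearrangement (MeC(OEt)3, cat. EtCO2H, 140 °C) should deliver the two-carbon unit to the ring carbon anti to the isopropyl group and give ethyl 2-[(1R,3R)-1-methyl-2-methylidene-3-(propan-2-yl)cyclopentyl]acetate F2. DIBAL-H at −78 °C should give 2-[(1R,3R)-1-methyl-2-methylidene-3-(propan-2-yl)cyclopentyl]acetaldehyde F3. Ozonolysis of the exocyclic methylene (O3, then Me2S) should give 2-[(1R,3R)-1-methyl-2-oxo-3-(propan-2-yl)cyclopentyl]acetaldehyde F4, and aldehyde-selective Wittig methylenation (Ph3P=CH2, 1 equiv, −78 °C) should then give 11.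

Step 6. The enolate may deprotonate the hindered ketone instead of adding to it, with loss of configuration at the isopropyl-bearing carbon, or the adduct may revert by retro-aldol. The fallback starts with an irreversible Reformatsky addition; it sets out from 11 and comes back at 15. Zinc and ethyl bromoacetate (THF, reflux) should give ethyl 2-[(1S,2R,5R)-1-hydroxy-2-methyl-5-(propan-2-yl)-2-(prop-2-en-1-yl)cyclopentyl]acetate F5 with the same facial preference. MeNHOMe·HCl with i-PrMgCl should convert it into 2-[(1S,2R,5R)-1-hydroxy-2-methyl-5-(propan-2-yl)-2-(prop-2-en-1-yl)cyclopentyl]-N-methoxy-N-methylacetamide F6, and isopropenylmagnesium bromide should then give 15.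

Step 8. Ligand exchange at the hindered tertiary hydroxyl may be slow, so that undirected reduction competes and the anti selectivity erodes. The fallback sets C5 by inversion instead; it sets out from 16 and comes back at 20. Narasaka–Prasad reduction (Et2BOMe, NaBH4, THF–MeOH, −78 °C) should give the syn (cis) diol (3R,3aS,5S,8aR)-6,8a-dimethyl-3-(propan-2-yl)-1,2,3,3a,4,5,8,8a-octahydroazulene-3a,5-diol F7. Mitsunobu esterification of F7 with 3,4-dimethoxybenzoic acid (PPh3, DIAD) should invert C5 and give 20 directly.

Further compounds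
F1 | step 4 | [(5R)-2-methyl-5-(propan-2-yl)cyclopent-1-en-1-yl]methanol | OCC1=C(C)CC[C@@H]1C(C)C
F2 | step 4 | ethyl 2-[(1R,3R)-1-methyl-2-methylidene-3-(propan-2-yl)cyclopentyl]acetate | C=C1[C@@H](C(C)C)CC[C@]1(C)CC(=O)OCC
F3 | step 4 | 2-[(1R,3R)-1-methyl-2-methylidene-3-(propan-2-yl)cyclopentyl]acetaldehyde | C=C1[C@@H](C(C)C)CC[C@]1(C)CC=O
F4 | step 4 | 2-[(1R,3R)-1-methyl-2-oxo-3-(propan-2-yl)cyclopentyl]acetaldehyde | O=C1[C@@H](C(C)C)CC[C@]1(C)CC=O
F5 | step 6 | ethyl 2-[(1S,2R,5R)-1-hydroxy-2-methyl-5-(propan-2-yl)-2-(prop-2-en-1-yl)cyclopentyl]acetate | CCOC(=O)C[C@]1(O)[C@@H](C(C)C)CC[C@]1(C)CC=C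
F6 | step 6 | 2-[(1S,2R,5R)-1-hydroxy-2-methyl-5-(propan-2-yl)-2-(prop-2-en-1-yl)cyclopentyl]-N-methoxy-N-methylacetamide | CON(C)C(=O)C[C@]1(O)[C@@H](C(C)C)CC[C@]1(C)CC=C
F7 | step 8 | (3R,3aS,5S,8aR)-6,8a-dimethyl-3-(propan-2-yl)-1,2,3,3a,4,5,8,8a-octahydroazulene-3a,5-diol | O[C@H]1C[C@]2(O)[C@@H](C(C)C)CC[C@]2(C)CC=C1C
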